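Slowness sets in abruptly in the north-east run: from 5.00 min to 20.0 min product goes from 26.7% to 26.3%, a drift of 0.4 percentage points against a scatter of 0.3 points. The flask asked about is that same run, followed on.

- north-east: substrate 0.020 M; reagent 0.060 M; free catalyst 10 µM; the very flask that is asked about, followed so far
- flask: substrate 0.020 M; reagent 0.0600 M; free catalyst 10 µM; time 30 min

north-east run (percent of the substrate charged)

| time / min | product / % | substrate / % |
|---|---|---|
| 1.33 | 22.1 | 52.9 |
| 2.50 | 25.7 | 50.5 |
| 5.00 | 26.7 | 49.3 |
| 10.0 | 26.6 | 48.8 |
| 20.0 | 26.3 | 49.0 |

(standard deviation of a reading: 0.3 percentage points)

- product that was removed still counts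
- steps under discussion: substrate + free catalyst <-> free catalyst + open intermediate; free catalyst + open intermediate <-> catalyst intermediate; reagent + catalyst intermediate <-> free catalyst + product; reagent + free catalyst -> spent catalyst
- additions bring no volume worth counting

- Sunday's: change nothing and wait 30 min more
- Thursday's: at 30 min add free catalyst, 100% of the amount charged, then wait 30 min
- Wednesday's: at 30 min add reagent, 50.0% of the amount charged, then wait 30 min
- Friday's: at 30 min take out 90% of the product then present, then wait 30 min

- product, in percent of the substrate first charged, at 30 min
- what to do for the largest gain in product; "none" if nothing gains more than 2 percentage points (Sunday's / Thursday's / Wednesday's / Friday's / none)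
- product present, with what was taken out counted in, in percent of the substrate first charged, after Sunday's
- product present, with what was taken out counted in, in percent of the substrate first charged, after Friday's

The north-east flask can be read as a ladder of time scales. On the fastest rung, by 1.33 min, the readings leave 25.0% of the substrate unaccounted for. This must be open intermediate, because the catalyst charge equals 0.0500% of the substrate and can hold no such share. On the next rung the gap between product and its plateau closes at a rate k, read from the early points as 1.30 min⁻¹.

The plateau reads 26.5% on average, and reagent goes into product and into spent catalyst, which can take up 10 µM, so 91.1% of the reagent stays free. Reagent is therefore not the limiting reagent, and it can be frozen at its charge. The loss of free catalyst to spent catalyst is then pseudo-first-order, and this reckoning reads k as that loss, though the readings do not exclude an equilibrium. On the last rung, 30 min spans 39.0 lifetimes of the catalyst.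

The plateau, taken on 0.020 M of substrate and 10 µM of catalyst, comes to 531: this is the turnover number T, moles of product per mole of catalyst charged. Waiting, more reagent or taking product out adds no catalyst, so this reckoning holds the flask at 26.5% under each of them. Thursday's dose offers T again, worth 27 points. That figure is to be shaved, since substrate and open intermediate together are down to 73.5% of the charge, yet it stands far above the margin of 2 points.

The forecast stands at 26.5%, 26.5% after Sunday's and 26.5% after Friday's, and names Thursday's: “Fresh catalyst gives a second burst”.

The flask gives 26.8%, with 26.8% after Sunday's, 26.8% after Friday's, and Thursday's as the best choice, at a gain of 21 points.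

    substrate + free catalyst ⇌ free catalyst + open intermediate (K = 0.990, k = 3700 M⁻¹ s⁻¹)
    free catalyst + open intermediate ⇌ catalyst intermediate (K = 430 M⁻¹, k = 6500 M⁻¹ s⁻¹)
    reagent + catalyst intermediate ⇌ free catalyst + product (K = 0.160, k = 2400 M⁻¹ s⁻¹)
    reagent + free catalyst → spent catalyst (k = 0.620 M⁻¹ s⁻¹)

At 3.00 min spent catalyst already stands at 98.1% of the catalyst charged. Thursday's second dose earns 421 turnovers, against a T of 531 for the first. For the neighbour charged with 1.7 × 10⁻⁵ M of free catalyst, T gives 45.1% of product, and that flask holds 43.1%.

The data come from a simulation on assumed constants, noise included.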